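Amounts first: this flask holds 34 mM of each substrate, 34 µM of catalyst and 102 mM of solid reagent, and the earlier runs differ from it in solid reagent or catalyst.

all flasks: left-handed substrate 34 mM; right-handed substrate 34 mM

| flask | solid reagent | catalyst | remark | time |
|---|---|---|---|---|
| south-east | 51 mM | 34 µM | run made earlier |  |
| west | 200 mM | 34 µM | run made earlier |  |
| north-east | 102 mM | 68 µM | run made earlier |  |
| flask | 102 mM | 34 µM |  | 8.0 h |

- south-east (time / h: left-handed product / %, left-handed substrate / %): 0.667: 0, 49.8; 2.00: 1.6, 48.0; 4.00: 3.7, 47.1; 6.00: 5.7, 46.1; 8.00: 7.2, 45.1
- west (time / h: left-handed product / %, left-handed substrate / %): 0.667: 0.5, 49.8; 2.00: 1.7, 48.2; 4.00: 4.0, 47.3; 6.00: 5.7, 45.3; 8.00: 7.6, 45.2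
- north-east (time / h: left-handed product / %, left-handed substrate / %): 0.667: 0.8, 49.2; 1.33: 2.1, 48.2; 2.50: 3.8, 46.6; 4.00: 6.9, 45.5; 8.00: 12.8, 42.1

(scatter of a reading: 0.3 percentage points)

1. amount of left-handed product at 8.0 h, in percent of the left-handed substrate and right-handed substrate together charged
2. the change that raises the amount of left-handed product at 8.0 h, in percent of the left-handed substrate and right-handed substrate together charged most ("none" if none brings more than 2 percentage points) (beta / theta / epsilon / none)
3. amount of left-handed product at 8.0 h, in percent of the left-handed substrate and right-handed substrate together charged, after epsilon

- beta: doubling the dissolution coefficient of the solid reagent, all else as stated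
- theta: doubling the amount of catalyst, all else as stated
- epsilon: doubling the solubility of the solid reagent, all else as stated

- catalyst is single-handed; left-handed substrate and right-handed substrate are mirror images of each other, charged as a racemate, each of them at the stated concentration
- solid reagent is a solid; its amount is given per volume of the solution
- at the start none of the solid reagent is in solution

**Question: what does the amount of solid charged do?**
Going from 51 mM in the south-east run to 200 mM in the west run moves left-handed product at 8.00 h from 7.2 % to 7.6 %. That step of 0.4 percentage points compares with a scatter of 0.3 points on each reading, so I read a zero-order dependence on the solid charged and average the two runs into 0.00925 /h. This is the pace: the fraction of both substrates charged that becomes left-handed product per hour at 34 µM of catalyst.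

**Question: and this flask?**
Its solid charge lies between those two and its catalyst is the same, so my figure is the pace times 8.0 h, or 7.40 %.

**Question: what does twice the catalyst buy?**
The north-east run is that change and reads 12.8 %, which is 1.73 times the pace reckoning.

**Question: if the solid charge does nothing, does the dissolved amount do nothing?**
That does not follow: the runs vary the charge, not the solubility. Assuming that the dissolved amount follows the solubility and that the pace is first order in it, both untested, my reckoning has epsilon double the pace and give 14.8 % in this flask, more than the 12.8 % read in the north-east run. I therefore choose epsilon. The reading to watch in a repeat is left-handed product against the pace times the time.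

The forecast gives 7.4 %, the same as my figure, but it names theta and puts epsilon at 11.5 %, saying “it can at most about match theta”.

    solid reagent ⇌ partner, rate k1*(cs1 - [partner]) while solid is left; crystals form when [partner] > cs1 (solubility = 2.00 mM, k = 0.0370 /min)
    partner + catalyst + right-handed substrate → catalyst + right-handed product (k = 130 /M²/min)
    partner + catalyst + left-handed substrate → catalyst + left-handed product (k = 6300 /M²/min)
    left-handed substrate ⇌ right-handed substrate (k = 0.00500 /min)

The flask gives 7.79 % against the reckoned 7.40 %, and the best change is epsilon. Epsilon adds 7.1 points and reaches 14.9 %, against the doubled-pace 14.8 %, while theta adds 5.3 points and beta 0.82 points. On this choice the forecast and the flask part. At 8.00 h, partner stands at 1.69 mM in this flask, under its solubility of 2.0 mM. The neighbouring flask, charged with 61 mM of solid reagent, has the same catalyst and lies inside the charges behind the pace, so the reckoning again gives 7.40 %. It gives 7.79 %, with 88.4 % of its solid reagent remaining, against 93.0 % in this flask.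

The runs were computed for substances that don't exist; the scatter is artificial.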